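**Retrosynthetic overview**
1. Ring C is formed last and in one step. The pyranone is cut at C4–C3 and O1–C2 (oxidative [4+2] annulation, the new step) into 2,6-dihydroxy-4-methoxybenzaldehyde (ring A plus C4) and the aryl ynol ether 1-(methoxyethynyl)-4-(prenyloxy)benzene (C2, C3, the 3-OMe and ring B).
2. The aldehyde has two equivalent ortho OH groups, so ring closure can only give the 5-hydroxy-7-methoxy pattern. It comes from 2,4,6-trihydroxybenzaldehyde by one O-methylation at the 4-OH.
3. The ynol ether comes from a Negishi coupling of methoxyethynylzinc chloride (from chloroacetaldehyde dimethyl acetal) with 1-iodo-4-(prenyloxy)benzene, itself made from 4-iodophenol and prenyl bromide.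
4. Rings A and B are bought as benzenes; ring C is the only ring that is built.

Assumption: the target has no stereocentre and no stereogenic double bond, so "the single enantiomer given" is read as the one achiral compound of the SMILES.

**Route**

Step 1
Reactants: 1 4-iodophenol; 2 1-bromo-3-methylbut-2-ene (prenyl bromide)
Product: 3 1-iodo-4-[(3-methylbut-2-en-1-yl)oxy]benzene
Conditions: K2CO3 (1.5 equiv), acetone, reflux
Reagents that add atoms: none
Why: Williamson ether synthesis, SN2 attack of the phenoxide on the primary allylic bromide; no stereocentre is formed.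

Step 2
Reactants: 4 2-chloro-1,1-dimethoxyethane (chloroacetaldehyde dimethyl acetal); 3 1-iodo-4-[(3-methylbut-2-en-1-yl)oxy]benzene
Product: 7 1-(methoxyethynyl)-4-[(3-methylbut-2-en-1-yl)oxy]benzene, via lithium methoxyacetylide 5 (not isolated), via (methoxyethynyl)zinc chloride 6 (not isolated)
Conditions: LiNEt2 (3.1 equiv, from Et2NH and n-BuLi), THF, 0 °C; ZnCl2 (1.1 equiv), 0 °C; then 3 (0.8 equiv), Pd(PPh3)4 (3 mol %), 25 °C
Reagents that add atoms: lithium diethylamide, CCN(CC)[Li]; zinc dichloride, Cl[Zn]Cl
Why: LiNEt2 removes MeOH and HCl from 4 and lithiates the resulting methoxyacetylene (supplying the lithium of 5), ZnCl2 transmetalates 5 to 6 (supplying its zinc and chlorine), and a Negishi coupling then joins 6 to 3 with loss of the zinc halide, zerovalent palladium inserting into the C–I bond at 25 °C much faster than it ionises the prenyl ether; no stereocentre is formed.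

Step 3
Reactants: 8 2,4,6-trihydroxybenzaldehyde
Product: 9 2,6-dihydroxy-4-methoxybenzaldehyde
Conditions: Me2SO4 (1.0 equiv), K2CO3 (1.0 equiv), acetone, 0 to 25 °C
Reagents that add atoms: dimethyl sulfate, COS(=O)(=O)OC
Why: Chemoselective Williamson O-methylation, since the 4-OH (para to CHO, not hydrogen-bonded) is the most acidic and most nucleophilic phenol while the ortho OH groups are held back by chelation to C=O; one equivalent of base and of a hard methylating agent limits over- and C-methylation, and no stereocentre is formed.

Step 4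
Reactants: 9 2,6-dihydroxy-4-methoxybenzaldehyde; 7 1-(methoxyethynyl)-4-[(3-methylbut-2-en-1-yl)oxy]benzene
Product: 10 5-hydroxy-3,7-dimethoxy-2-{4-[(3-methylbut-2-en-1-yl)oxy]phenyl}-4H-chromen-4-one (target)
Conditions: [(C5Me5)RhCl2]2 (2.5 mol %), CsOAc (20 mol %), Ag2CO3 (1.1 equiv), 4 Å MS, toluene, 80 °C, N2; 7 (1.3 equiv) added over 4 h
Reagents that add atoms: none
Why: Proposed new method: oxidative [4+2] annulation of a salicylaldehyde with an aryl ynol ether, the closest known reaction being the rhodium-catalysed oxidative coupling of salicylaldehydes with diaryl and dialkyl alkynes to 2,3-disubstituted chromones, which has not been shown for alkynyl ethers; phenoxide-directed cleavage of the formyl C–H bond by trivalent rhodium gives a five-membered acyl rhodacycle, the polarised alkyne MeO–C≡C–Ar inserts so that the acyl carbon bonds to the electron-poor OMe-bearing carbon and rhodium to the aryl-bearing carbon (electronic bias and the usual aryl-next-to-metal preference agree), C–O reductive elimination from the seven-membered oxa-rhodacycle closes ring C as the 3-methoxyflavone, and Ag2CO3 returns monovalent rhodium to the trivalent state while serving as the only stoichiometric base, so no carboxylic acid builds up to add across the ynol ether; the two ortho OH groups of 9 are equivalent, so one constitution results and the unused OH becomes the chelated 5-OH; no stereocentre is formed.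

**Compound list**
1 | 4-iodophenol | Oc1ccc(I)cc1 | starting material
2 | 1-bromo-3-methylbut-2-ene (prenyl bromide) | CC(C)=CCBr | starting material
3 | 1-iodo-4-[(3-methylbut-2-en-1-yl)oxy]benzene | CC(C)=CCOc1ccc(I)cc1 | intermediate
4 | 2-chloro-1,1-dimethoxyethane | COC(CCl)OC | starting material
5 | lithium methoxyacetylide | [Li]C#COC | intermediate
6 | (methoxyethynyl)zinc chloride | COC#C[Zn]Cl | intermediate
7 | 1-(methoxyethynyl)-4-[(3-methylbut-2-en-1-yl)oxy]benzene | COC#Cc1ccc(OCC=C(C)C)cc1 | intermediate
8 | 2,4,6-trihydroxybenzaldehyde | O=Cc1c(O)cc(O)cc1O | starting material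
9 | 2,6-dihydroxy-4-methoxybenzaldehyde | COc1cc(O)c(C=O)c(O)c1 | intermediate
10 | 5-hydroxy-3,7-dimethoxy-2-{4-[(3-methylbut-2-en-1-yl)oxy]phenyl}-4H-chromen-4-one | COc1cc(O)c2c(=O)c(OC)c(-c3ccc(OCC=C(C)C)cc3)oc2c1 | target

**Step count and risks**
Total steps: 4. Longest linear sequence: 3 (steps 1, 2, 4).

Steps most likely to fail:

1. Step 4 (the proposed new annulation). The main risks are:
- addition of water or of the phenol across the acid-sensitive ynol ether, which would give methyl arylacetate-type by-products;
- loss of methoxide from the alkenyl rhodium intermediate, which would give an ynone and then the flavone without the 3-OMe;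
- insertion with the opposite regiochemistry;
- binding of the 5-hydroxy-4-keto product to rhodium.

The fallback uses known chemistry only and gives up the annulation for the classical ketone route. It sets out from prenyl bromide 2, the one route compound it keeps, together with bought 4-(benzyloxy)benzoic acid and bought 2-methoxy-1-(2,4,6-trihydroxyphenyl)ethanone, and it comes back to the route at target 10. 4-(Benzyloxy)benzoic acid is dehydrated with DCC (CH2Cl2, 25 °C) to 4-(benzyloxy)benzoic anhydride F1. Heating the methoxy ketone with F1 and Et3N at 160 °C, then KOH in aqueous MeOH at reflux (Allan–Robinson flavone synthesis), gives 2-[4-(benzyloxy)phenyl]-5,7-dihydroxy-3-methoxy-4H-chromen-4-one F2. Me2SO4 (1.05 equiv), K2CO3, acetone, reflux methylates only the non-chelated 7-OH and gives 2-[4-(benzyloxy)phenyl]-5-hydroxy-3,7-dimethoxy-4H-chromen-4-one F3. Hydrogenolysis (H2, Pd/C, EtOAc–THF, 25 °C) gives 5-hydroxy-2-(4-hydroxyphenyl)-3,7-dimethoxy-4H-chromen-4-one F4 (kumatakenin). Alkylation of F4 with 2 (K2CO3, acetone, reflux) at the free 4'-OH gives 10, the chelated 5-OH staying untouched. The benzyl group is used because a prenyl ether would not survive 160 °C without Claisen rearrangement.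

2. Step 2 (ynol ether by Negishi coupling). The risks are incomplete formation of 5, sluggish transmetalation in the presence of LiOMe and amine, and loss of 7 on acidic silica; 7 should be purified on base-washed silica or alumina. The fallback makes the alkyne by elimination instead of cross-coupling; it sets out from 3 and comes back at 7. Iodine–magnesium exchange on 3 (i-PrMgCl·LiCl, THF, −20 °C) gives {4-[(3-methylbut-2-en-1-yl)oxy]phenyl}magnesium chloride F5. Acylation of F5 with the Weinreb amide N,2-dimethoxy-N-methylacetamide gives 2-methoxy-1-{4-[(3-methylbut-2-en-1-yl)oxy]phenyl}ethanone F6. KHMDS and PhNTf2 (THF, −78 °C) trap the chelated enolate as (Z)-2-methoxy-1-{4-[(3-methylbut-2-en-1-yl)oxy]phenyl}ethenyl trifluoromethanesulfonate F7. KOt-Bu (THF, −78 to 0 °C) then removes H and triflate anti to each other and gives 7.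

3. Step 3 (mono-methylation of 8). The risk is a mixture of 9, the 4,6-dimethyl ether and unreacted 8. The fallback replaces kinetic mono-alkylation by over-alkylation followed by chelation-directed dealkylation; it sets out from 8 and comes back at 9. Me2SO4 (2.2 equiv), K2CO3, acetone, reflux methylates every OH except the chelated one and gives 2-hydroxy-4,6-dimethoxybenzaldehyde F8. AlCl3 (3 equiv), CH2Cl2, reflux then cleaves only the methyl ether ortho to the formyl group and gives 9, the para OMe being out of reach of the carbonyl-bound Lewis acid.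

**Further compounds**
F1 | step 4 | 4-(benzyloxy)benzoic anhydride | O=C(OC(=O)c1ccc(OCc2ccccc2)cc1)c1ccc(OCc2ccccc2)cc1
F2 | step 4 | 2-[4-(benzyloxy)phenyl]-5,7-dihydroxy-3-methoxy-4H-chromen-4-one | Oc1cc(O)c2c(=O)c(OC)c(-c3ccc(OCc4ccccc4)cc3)oc2c1
F3 | step 4 | 2-[4-(benzyloxy)phenyl]-5-hydroxy-3,7-dimethoxy-4H-chromen-4-one | COc1cc(O)c2c(=O)c(OC)c(-c3ccc(OCc4ccccc4)cc3)oc2c1
F4 | step 4 | 5-hydroxy-2-(4-hydroxyphenyl)-3,7-dimethoxy-4H-chromen-4-one | COc1cc(O)c2c(=O)c(OC)c(-c3ccc(O)cc3)oc2c1
F5 | step 2 | {4-[(3-methylbut-2-en-1-yl)oxy]phenyl}magnesium chloride | Cl[Mg]c1ccc(OCC=C(C)C)cc1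
F6 | step 2 | 2-methoxy-1-{4-[(3-methylbut-2-en-1-yl)oxy]phenyl}ethanone | COCC(=O)c1ccc(OCC=C(C)C)cc1
F7 | step 2 | (Z)-2-methoxy-1-{4-[(3-methylbut-2-en-1-yl)oxy]phenyl}ethenyl trifluoromethanesulfonate | CO/C=C(/c1ccc(OCC=C(C)C)cc1)OS(=O)(=O)C(F)(F)F
F8 | step 3 | 2-hydroxy-4,6-dimethoxybenzaldehyde | COc1cc(O)c(C=O)c(OC)c1
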